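The acid is traced back to its methyl ester, the chain ketone to a dioxolane and the arene to a cyclohexane-1,3-dione, whose ring is cut at C1–C6 and C3–C4.
Enabling feature: in the benzene ring, C1 (carboxyl), C2 (OH) and C3 (H) repeat the skeleton of an acetoacetate. C4 (OMe), C5 (H) and C6 (2-oxotridecyl chain) repeat the ester carbon, α-carbon and β-carbon of a 2-enoate, so the meta-dioxygenated ring is a 2,4-dioxocyclohexanecarboxylate two hydrogens away.
The enoate is cut at its C=C bond (the future C5–C6) to a stabilised ylide and a β-ketal aldehyde. The aldehyde is cut at the chain C1'–C2' bond to a two-carbon unit from Meldrum's acid and dodecanoyl chloride.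
Forward: the chain is built linearly (steps 1–5) and the only ring closes in step 6. Step 7 aromatises it, methylates the C4 oxygen and removes the ketal, and step 8 cleaves the ester.
Stereochemistry: the target has no stereocentre. The two ring stereocentres made in step 6 are racemic and vanish in step 7, and the E geometry set by the ylide in step 5 is not carried on.

Key step: step 6

Remark: 3 is written as its enol and 11 as its triketo form although both are tautomeric mixtures; 10 and 11 are racemic mixtures of diastereomers, so their SMILES carry no stereodescriptors.

Step 1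
Reactants: 1 dodecanoyl chloride; 2 Meldrum's acid (2,2-dimethyl-1,3-dioxane-4,6-dione)
Product: 3 5-(1-hydroxydodecylidene)-2,2-dimethyl-1,3-dioxane-4,6-dione
Conditions: pyridine (2.2 equiv), CH2Cl2, 0 °C to rt; 1 M HCl wash
Reagents that add atoms: none
Why: Meldrum's acid (pKa about 5) is C-acylated by an acid chloride under pyridine alone, and the product rests as a hydrogen-bonded enol that resists a second acylation (C-acylation of an active methylene compound).

Step 2
Reactants: 3 5-(1-hydroxydodecylidene)-2,2-dimethyl-1,3-dioxane-4,6-dione
Product: 4 methyl 3-oxotetradecanoate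
Conditions: MeOH, reflux
Reagents that add atoms: methanol, CO
Why: Heating an acyl Meldrum's acid in an alcohol opens the dioxanedione and expels acetone and CO2, the standard alcoholysis–decarboxylation route to β-keto esters.

Step 3
Reactants: 4 methyl 3-oxotetradecanoate
Product: 5 methyl 2-(2-undecyl-1,3-dioxolan-2-yl)acetate
Conditions: HOCH2CH2OH (3 equiv), p-TsOH·H2O (5 mol %), toluene, Dean–Stark trap, reflux
Reagents that add atoms: ethylene glycol, OCCO
Why: Acid-catalysed ketalisation with azeotropic removal of water takes only the ketone carbonyl and so masks the future chain ketone for steps 4 to 6.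

Step 4
Reactants: 5 methyl 2-(2-undecyl-1,3-dioxolan-2-yl)acetate
Product: 6 2-(2-undecyl-1,3-dioxolan-2-yl)acetaldehyde
Conditions: iBu2AlH (1.1 equiv), CH2Cl2, −78 °C; MeOH, then aq. potassium sodium tartrate
Reagents that add atoms: none
Why: At −78 °C the aluminium hemiacetal from one hydride transfer, stabilised by chelation to a dioxolane oxygen, persists until the quench, so the partial ester reduction stops at the aldehyde as is known for β-ketal esters.

Step 5
Reactants: 6 2-(2-undecyl-1,3-dioxolan-2-yl)acetaldehyde (used crude); 7 methyl (triphenylphosphoranylidene)acetate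
Product: 8 methyl (E)-4-(2-undecyl-1,3-dioxolan-2-yl)but-2-enoate
Conditions: CH2Cl2, rt
Reagents that add atoms: none
Why: The Wittig reaction with a stabilised ylide runs without added base, which spares the elimination-prone β-ketal aldehyde, and it should give the E-enoate.

Step 6
Reactants: 8 methyl (E)-4-(2-undecyl-1,3-dioxolan-2-yl)but-2-enoate; 9 methyl acetoacetate
Product: 11 methyl 2,4-dioxo-6-[(2-undecyl-1,3-dioxolan-2-yl)methyl]cyclohexane-1-carboxylate, via Michael adduct 10 (not isolated)
Conditions: 9 (2 equiv), NaOMe (1.6 equiv), MeOH, rt then reflux; then 1 M HCl to pH 4, 0 °C, EtOAc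
Reagents that add atoms: none
Why: The sodium enolate of 9 adds through its α-carbon to the β-carbon of 8 (Michael addition, C1–C6 bond) to give 10, and proton exchange in methanol then makes available the terminal methyl ketone enolate of 10, whose carbon attacks the former enoate ester carbonyl and expels methoxide (intramolecular Claisen condensation, C3–C4 bond). The closest known reaction type is the Michael–Claisen annulation of acetoacetates with crotonates and higher 2-alkenoates to dihydroorsellinates and their 6-alkyl homologues. The one ring closes in the favoured 6-(enolendo)-exo-trig mode, and no other carbon–carbon closure competes because every other enolate–carbonyl pair in 10 would give a four-membered ring. Both reversible stages are drawn forward by deprotonation of the cyclic β-diketone (pKa about 5) to its delocalised sodium salt, which is protonated only at pH 4 and 0 °C so that the dioxolane is kept. C1 and C6 arise as racemic stereocentres with no controlling element beyond equilibration of the acidic C1 towards the trans arrangement, and none is needed because both become sp2 in step 7. The selectivity required is conjugate addition in preference to γ-deprotonation of 8 with vinylogous E1cB opening of the dioxolane; it is secured by holding 9 in excess over NaOMe so that the working base is the weakly basic acetoacetate enolate, by the reversibility of such an opening (the tethered alkoxide can add back), and by the ketal, which leaves only the carbonyls destined to become C2 and C4 open to condensation.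

Step 7
Reactants: 11 methyl 2,4-dioxo-6-[(2-undecyl-1,3-dioxolan-2-yl)methyl]cyclohexane-1-carboxylate
Product: 13 methyl 2-hydroxy-4-methoxy-6-(2-oxotridecyl)benzoate, via aromatic ketal 12 (not isolated)
Conditions: I2 (1.1 equiv), MeOH, reflux; then 2 M aq. HCl, rt; aq. Na2S2O3 wash
Reagents that add atoms: methanol, CO; water, O
Why: Acid-catalysed enol etherification by methanol at the unhindered C4 carbonyl, α-iodination of the remaining β-keto ester at C1, loss of HI and tautomerisation should give the 4-methoxysalicylate, with the C2 oxygen left free because it is hydrogen-bonded to the ester (iodine–methanol oxidative aromatisation of cyclohexenones and cyclohexane-1,3-diones); the HI released already attacks the dioxolane, so its hydrolysis is deliberately completed with aqueous HCl in the same flask.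

Step 8
Reactants: 13 methyl 2-hydroxy-4-methoxy-6-(2-oxotridecyl)benzoate
Product: 14 2-hydroxy-4-methoxy-6-(2-oxotridecyl)benzoic acid (CNP0171260.0)
Conditions: KOH (10 equiv), MeOH–H2O, 65 °C, Ar; then 1 M HCl to pH 2, 0 °C, immediate extraction
Reagents that add atoms: potassium hydroxide, [K+].[OH-]
Why: Saponification, normally slow for a 2,6-disubstituted salicylate, is assisted by the neighbouring 2-oxoalkyl group, whose hydrate or enolate oxygen can relay the acyl group; the carboxylate formed is inert, and acidification in the cold avoids enol lactonisation and decarboxylation.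

Compound list
1 | dodecanoyl chloride | CCCCCCCCCCCC(=O)Cl | starting material
2 | Meldrum's acid (2,2-dimethyl-1,3-dioxane-4,6-dione) | CC1(C)OC(=O)CC(=O)O1 | starting material
3 | 5-(1-hydroxydodecylidene)-2,2-dimethyl-1,3-dioxane-4,6-dione | CCCCCCCCCCCC(O)=C1C(=O)OC(C)(C)OC1=O | intermediate
4 | methyl 3-oxotetradecanoate | CCCCCCCCCCCC(=O)CC(=O)OC | intermediate
5 | methyl 2-(2-undecyl-1,3-dioxolan-2-yl)acetate | CCCCCCCCCCCC1(CC(=O)OC)OCCO1 | intermediate
6 | 2-(2-undecyl-1,3-dioxolan-2-yl)acetaldehyde | CCCCCCCCCCCC1(CC=O)OCCO1 | intermediate
7 | methyl (triphenylphosphoranylidene)acetate | COC(=O)C=P(c1ccccc1)(c1ccccc1)c1ccccc1 | starting material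
8 | methyl (E)-4-(2-undecyl-1,3-dioxolan-2-yl)but-2-enoate | CCCCCCCCCCCC1(C/C=C/C(=O)OC)OCCO1 | intermediate
9 | methyl acetoacetate | CC(=O)CC(=O)OC | starting material
10 | dimethyl 2-acetyl-3-[(2-undecyl-1,3-dioxolan-2-yl)methyl]pentanedioate (Michael adduct) | CCCCCCCCCCCC1(CC(CC(=O)OC)C(C(C)=O)C(=O)OC)OCCO1 | intermediate
11 | methyl 2,4-dioxo-6-[(2-undecyl-1,3-dioxolan-2-yl)methyl]cyclohexane-1-carboxylate | CCCCCCCCCCCC1(CC2CC(=O)CC(=O)C2C(=O)OC)OCCO1 | intermediate
12 | methyl 2-hydroxy-4-methoxy-6-[(2-undecyl-1,3-dioxolan-2-yl)methyl]benzoate (aromatic ketal) | CCCCCCCCCCCC1(Cc2cc(OC)cc(O)c2C(=O)OC)OCCO1 | intermediate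
13 | methyl 2-hydroxy-4-methoxy-6-(2-oxotridecyl)benzoate | CCCCCCCCCCCC(=O)Cc1cc(OC)cc(O)c1C(=O)OC | intermediate
14 | 2-hydroxy-4-methoxy-6-(2-oxotridecyl)benzoic acid | CCCCCCCCCCCC(=O)Cc1cc(OC)cc(O)c1C(=O)O | target

Total step count: 8
Longest linear sequence: 8 steps (1 to 14); 2, 7 and 9 enter as purchased materials.

Steps most likely to fail

Step 6. The risks are γ-deprotonation of the enoate followed by vinylogous β-elimination that opens the dioxolane, reversal of the Michael addition at reflux, and a sluggish Claisen closure. The fallback sets out from 6 and returns at 11 by exchanging the roles of donor and acceptor. Aldehyde 6 is olefinated with purchased 1-(triphenylphosphoranylidene)propan-2-one (CH2Cl2, rt) to (E)-5-(2-undecyl-1,3-dioxolan-2-yl)pent-3-en-2-one F1. Dimethyl malonate and NaOMe in MeOH add to this much more electrophilic enone at or below room temperature. The adduct is dimethyl 2-[4-oxo-1-(2-undecyl-1,3-dioxolan-2-yl)pentan-2-yl]propanedioate F2, in which the ketal is insulated from every acidic position. Heating then closes the methyl ketone enolate onto one malonate ester (ring bonds C1–C6 and C2–C3), the known malonate–enone route to 6-alkyl-2,4-dioxocyclohexanecarboxylates, and delivers the same dione 11.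

Step 7. The risks are methylation of the C2 oxygen as well, nuclear iodination of the electron-rich ring, and incomplete dehydrogenation. The fallback sets out from 11 and returns at 13 by separating dehydrogenation from methylation. Br2 (1 equiv) in DMF at 0 °C followed by warming to 80 °C is the known bromination–dehydrobromination of this class of diones. After stirring with dilute aqueous HCl it should give methyl 2,4-dihydroxy-6-(2-oxotridecyl)benzoate F3. MeI (1 equiv) and K2CO3 in acetone then alkylate only the C4 hydroxyl, because the C2 hydroxyl is hydrogen-bonded to the ester, giving 13.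

Step 8. The risks are acylation of the side-chain enolate carbon by the ester (closure to a naphthalene ring), slow attack of hydroxide on the hindered chelated ester, and lactonisation or loss of CO2 on acidification. The fallback sets out from 13 and returns at 14 by removing the ester methanol before any base is used. p-TsOH (cat.) in refluxing toluene with distillative removal of methanol converts 13 into the enol lactone 8-hydroxy-6-methoxy-3-undecyl-1H-isochromen-1-one F4. Aqueous KOH in EtOH opens this lactone directly to the carboxylate, the standard isocoumarin-to-keto-acid hydrolysis, and acidification in the cold gives 14.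

Further compounds
F1 | step 6 | (E)-5-(2-undecyl-1,3-dioxolan-2-yl)pent-3-en-2-one | CCCCCCCCCCCC1(C/C=C/C(C)=O)OCCO1
F2 | step 6 | dimethyl 2-[4-oxo-1-(2-undecyl-1,3-dioxolan-2-yl)pentan-2-yl]propanedioate | CCCCCCCCCCCC1(CC(CC(C)=O)C(C(=O)OC)C(=O)OC)OCCO1
F3 | step 7 | methyl 2,4-dihydroxy-6-(2-oxotridecyl)benzoate | CCCCCCCCCCCC(=O)Cc1cc(O)cc(O)c1C(=O)OC
F4 | step 8 | 8-hydroxy-6-methoxy-3-undecyl-1H-isochromen-1-one | CCCCCCCCCCCC1=Cc2cc(OC)cc(O)c2C(=O)O1
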